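**Retrosynthetic overview**
1. Target 10 ⇒ aldehyde 8 by a two-carbon Wittig homologation of the aryl aldehyde (side-chain C=C).
2. 8 ⇒ iodoaryl 1-arylallyl ether 5 by aryl-radical 5-exo cyclization with oxygen capture (C3–C3a bond, CH2–OH bond, C3 stereocentre).
3. 5 ⇒ 5-iodovanillin 4 + cinnamyl carbonate 3 by enantioselective allylic etherification (C2–O bond, C2 stereocentre).
4. 3 ⇒ 3,4-dimethoxycinnamyl alcohol 1 + Boc2O 2.
5. Ring order: both benzene rings are bought; the dihydrofuran ring is the only ring built (step 3).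

Assumption: the (Ra,Rc,Rc) enantiomer of the phosphoramidite ligand L is taken to give the (R)-ether 5; the sense is checked on the first run and the mirror-image ligand is used if it is opposite.

L = (Ra,Rc,Rc)-O,O'-(1,1'-binaphthyl-2,2'-diyl) N,N-bis[1-(2-methoxyphenyl)ethyl]phosphoramidite.

**Route**

Step 1
Reactants: 1 (E)-3-(3,4-dimethoxyphenyl)prop-2-en-1-ol; 2 di-tert-butyl dicarbonate
Product: 3 tert-butyl (E)-3-(3,4-dimethoxyphenyl)allyl carbonate
Conditions: Boc2O (1.2 equiv), DMAP (5 mol%), CH2Cl2, 0 °C to rt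
Reagents that add atoms: di-tert-butyl dicarbonate (compound 2), CC(C)(C)OC(=O)OC(=O)OC(C)(C)C
Why: DMAP-catalysed O-acylation of a primary allylic alcohol gives the tert-butyl carbonate, a leaving group that releases CO2 and its own base on ionization; no stereocentre is formed.

Step 2
Reactants: 3 tert-butyl (E)-3-(3,4-dimethoxyphenyl)allyl carbonate; 4 5-iodovanillin (4-hydroxy-3-iodo-5-methoxybenzaldehyde)
Product: 5 (R)-4-{[1-(3,4-dimethoxyphenyl)prop-2-en-1-yl]oxy}-3-iodo-5-methoxybenzaldehyde
Conditions: [Ir(cod)Cl]2 (2 mol%), ligand L (4 mol%), TBD (8 mol%), THF, 30 °C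
Reagents that add atoms: 5-iodovanillin (compound 4), COc1cc(C=O)cc(I)c1O
Why: Iridium-catalysed branched-selective asymmetric allylic etherification (Tsuji–Trost type): the tert-butoxide released on ionization deprotonates the acidic phenol, the phenoxide attacks the aryl-bearing terminus of the allyl-iridium complex, and the chiral ligand sets C2 as R; both ortho positions of the phenol are blocked, so only O-allylation is possible.

Step 3
Reactants: 5 (R)-4-{[1-(3,4-dimethoxyphenyl)prop-2-en-1-yl]oxy}-3-iodo-5-methoxybenzaldehyde; 6 dioxygen (air)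
Product: 8 (2R,3S)-2-(3,4-dimethoxyphenyl)-3-(hydroxymethyl)-7-methoxy-2,3-dihydrobenzofuran-5-carbaldehyde, via primary hydroperoxide 7 (not isolated)
Conditions: 4CzIPN [1,2,3,5-tetrakis(carbazol-9-yl)-4,6-dicyanobenzene] (3 mol%), Et3N (5 equiv), air, MeCN, blue LEDs, 0 °C; then PPh3 (1.2 equiv), rt; aq. NaHCO3 work-up
Reagents that add atoms: dioxygen (compound 6), O=O
Why: Proposed new method: a tin-free, halogen-atom-transfer-initiated aerobic oxy-arylative radical cyclization, in which photo-oxidation of Et3N by excited 4CzIPN gives an α-aminoalkyl radical that abstracts iodine from 5, the aryl radical closes 5-exo-trig onto the vinyl group through a Beckwith–Houk chair-like transition state with the C2 aryl group pseudo-equatorial (C3 trans to it, hence 3S from 2R, expected about 5–10:1 with the cis isomer removed by chromatography), the primary radical is captured by O2, the peroxyl radical takes a hydrogen atom from Et3N and so regenerates the chain carrier, and PPh3 reduces hydroperoxide 7 to the alcohol; the closest known reaction types are the tin hydride/air radical cyclization–oxygenation of aryl iodides and the photocatalytic halogen-atom-transfer activation of aryl iodides by α-aminoalkyl radicals, which have not been merged into one oxygenative cyclization nor run on an O-(1-arylallyl) iodophenol carrying a free aldehyde.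

Step 4
Reactants: 8 (2R,3S)-2-(3,4-dimethoxyphenyl)-3-(hydroxymethyl)-7-methoxy-2,3-dihydrobenzofuran-5-carbaldehyde; 9 (triphenylphosphoranylidene)acetaldehyde
Product: 10 4-O-methylbalanophonin, (E)-3-[(2R,3S)-2-(3,4-dimethoxyphenyl)-3-(hydroxymethyl)-7-methoxy-2,3-dihydrobenzofuran-5-yl]prop-2-enal
Conditions: Ph3P=CHCHO (1.3 equiv), toluene, 80 °C
Reagents that add atoms: (triphenylphosphoranylidene)acetaldehyde (compound 9), O=CC=P(c1ccccc1)(c1ccccc1)c1ccccc1
Why: Wittig olefination with a stabilized formyl ylide gives the (E)-enal, tolerates the free primary alcohol and does not touch the two sp3 stereocentres.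

**Compound list**
1 | (E)-3-(3,4-dimethoxyphenyl)prop-2-en-1-ol (3,4-dimethoxycinnamyl alcohol) | COc1ccc(/C=C/CO)cc1OC | starting material
2 | di-tert-butyl dicarbonate | CC(C)(C)OC(=O)OC(=O)OC(C)(C)C | starting material
3 | tert-butyl (E)-3-(3,4-dimethoxyphenyl)allyl carbonate | COc1ccc(/C=C/COC(=O)OC(C)(C)C)cc1OC | intermediate
4 | 5-iodovanillin (4-hydroxy-3-iodo-5-methoxybenzaldehyde) | COc1cc(C=O)cc(I)c1O | starting material
5 | (R)-4-{[1-(3,4-dimethoxyphenyl)prop-2-en-1-yl]oxy}-3-iodo-5-methoxybenzaldehyde | COc1ccc([C@@H](C=C)Oc2c(I)cc(C=O)cc2OC)cc1OC | intermediate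
6 | dioxygen (air) | O=O | starting material
7 | (2R,3S)-2-(3,4-dimethoxyphenyl)-3-(hydroperoxymethyl)-7-methoxy-2,3-dihydrobenzofuran-5-carbaldehyde (trans) | COc1ccc([C@@H]2Oc3c(OC)cc(C=O)cc3[C@H]2COO)cc1OC | intermediate
8 | (2R,3S)-2-(3,4-dimethoxyphenyl)-3-(hydroxymethyl)-7-methoxy-2,3-dihydrobenzofuran-5-carbaldehyde (trans) | COc1ccc([C@@H]2Oc3c(OC)cc(C=O)cc3[C@H]2CO)cc1OC | intermediate
9 | (triphenylphosphoranylidene)acetaldehyde | O=CC=P(c1ccccc1)(c1ccccc1)c1ccccc1 | starting material
10 | 4-O-methylbalanophonin, (E)-3-[(2R,3S)-2-(3,4-dimethoxyphenyl)-3-(hydroxymethyl)-7-methoxy-2,3-dihydrobenzofuran-5-yl]prop-2-enal | COc1ccc([C@@H]2Oc3c(OC)cc(/C=C/C=O)cc3[C@H]2CO)cc1OC | target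

**Step count**
Total steps: 4. Longest linear sequence: 4 steps (1 → 3 → 5 → 8 → 10).

**Three steps most likely to fail**

Step 2. The phenoxide of 4 is hindered and weakly nucleophilic, and the electron-rich product can re-ionize on the iridium catalyst, which would erode the ee and the branched-to-linear ratio. The fallback sets out from compound 4 (with commercial 3,4-dimethoxybenzaldehyde in place of 1–3) and comes back at compound 5. CH2=CHMgBr adds to 3,4-dimethoxybenzaldehyde (THF, 0 °C) to give racemic 1-(3,4-dimethoxyphenyl)prop-2-en-1-ol F1. A lipase kinetic resolution (Candida antarctica lipase B, vinyl acetate, MTBE, 30 °C) leaves (S)-1-(3,4-dimethoxyphenyl)prop-2-en-1-ol F2 and converts the other enantiomer into (R)-1-(3,4-dimethoxyphenyl)allyl acetate F3, which is discarded. A Mitsunobu etherification of F2 with 4 (PPh3, DIAD, toluene, −20 °C) then gives 5 with inversion at the carbinol carbon.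

Step 3 (the proposed new method). O2 can intercept the α-aminoalkyl radical before iodine transfer, the aldehyde can autoxidize, and the trans:cis ratio may be modest. The fallback uses known chemistry, sets out from compound 5 and comes back at compound 8. An aryl-radical 5-exo cyclization with nitroxide capture (Bu3SnH, TEMPO, benzene, 70 °C) gives (2R,3S)-2-(3,4-dimethoxyphenyl)-7-methoxy-3-{[(2,2,6,6-tetramethylpiperidin-1-yl)oxy]methyl}-2,3-dihydrobenzofuran-5-carbaldehyde F4. Reductive N–O cleavage (Zn, AcOH/THF/H2O, 60 °C) then releases alcohol 8.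

Step 4. The electron-rich aldehyde reacts slowly, and the product enal can react a second time with the ylide to give a dienal. The fallback sets out from compound 8 and comes back at compound 10. A Wittig reaction with Ph3P=CHCO2Et (toluene, 80 °C) gives ethyl (E)-3-[(2R,3S)-2-(3,4-dimethoxyphenyl)-3-(hydroxymethyl)-7-methoxy-2,3-dihydrobenzofuran-5-yl]prop-2-enoate F5. Reduction with i-Bu2AlH (CH2Cl2, −78 °C) gives (E)-3-[(2R,3S)-2-(3,4-dimethoxyphenyl)-3-(hydroxymethyl)-7-methoxy-2,3-dihydrobenzofuran-5-yl]prop-2-en-1-ol F6. MnO2 (CH2Cl2, rt) then oxidizes only the allylic alcohol of F6 to give 10.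

**Further compounds**
F1 | step 2 | racemic 1-(3,4-dimethoxyphenyl)prop-2-en-1-ol | COc1ccc(C(O)C=C)cc1OC
F2 | step 2 | (S)-1-(3,4-dimethoxyphenyl)prop-2-en-1-ol | COc1ccc([C@H](C=C)O)cc1OC
F3 | step 2 | (R)-1-(3,4-dimethoxyphenyl)allyl acetate | COc1ccc([C@@H](C=C)OC(C)=O)cc1OC
F4 | step 3 | (2R,3S)-2-(3,4-dimethoxyphenyl)-7-methoxy-3-{[(2,2,6,6-tetramethylpiperidin-1-yl)oxy]methyl}-2,3-dihydrobenzofuran-5-carbaldehyde | COc1ccc([C@@H]2Oc3c(OC)cc(C=O)cc3[C@H]2CON4C(C)(C)CCCC4(C)C)cc1OC
F5 | step 4 | ethyl (E)-3-[(2R,3S)-2-(3,4-dimethoxyphenyl)-3-(hydroxymethyl)-7-methoxy-2,3-dihydrobenzofuran-5-yl]prop-2-enoate | COc1ccc([C@@H]2Oc3c(OC)cc(/C=C/C(=O)OCC)cc3[C@H]2CO)cc1OC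
F6 | step 4 | (E)-3-[(2R,3S)-2-(3,4-dimethoxyphenyl)-3-(hydroxymethyl)-7-methoxy-2,3-dihydrobenzofuran-5-yl]prop-2-en-1-ol | COc1ccc([C@@H]2Oc3c(OC)cc(/C=C/CO)cc3[C@H]2CO)cc1OC
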